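**Retrosynthetic overview**

1. Target ⇒ its tetra-O-methyl ether; the four methyl ethers on the catechol rings (rings B) are removed last with BBr3.
2. Key disconnection: in each five-membered ring C, O1–C2 and C3–C3a are cut together. This releases two resorcinols (rings A) and the chain O=C3–C2=Cα(Ar)–Cα'(Ar)=C2'–C3'=O, used as 3,4-bis(3,4-dimethoxyphenyl)furan-2,5-dicarboxylic acid.
3. Enabling feature: the diene C2=Cα–Cα'=C2', with one ether oxygen on each terminus, is the opened form of a furan (C2, Cα, Cα', C2' are its four ring carbons; the furan oxygen stands in for O1 and O1' and leaves as water). C3a of ring A is the resorcinol carbon ortho to O1 and para to the C6 hydroxyl, the position that acylates by itself. The twofold symmetry lets one operation build both halves.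
4. Furan diacid ⇒ veratril + dimethyl diglycolate (Hinsberg furan synthesis); veratril ⇒ veratrole + oxalyl chloride.
5. Ring order: temporary furan ring first, then both rings C at once as the furan opens; rings A and B are bought.

Key step: step 3

Assumption: the (Z,Z) geometry of the natural product is taken to be the thermodynamically favoured arrangement of this tetrasubstituted diene (diene partner beside the ring oxygen, twisted aryl ring beside the C3 carbonyl), so that equilibration in acid delivers it.

**Route**

Step 1
Reactants: 1 veratrole (1,2-dimethoxybenzene, 2.1 equiv); 2 oxalyl chloride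
Product: 4 veratril [1,2-bis(3,4-dimethoxyphenyl)ethane-1,2-dione], via arylglyoxyloyl chloride 3 (not isolated)
Conditions: AlCl3 (2.4 equiv), CH2Cl2, 0 to 25 °C; then ice, aq HCl
Reagents that add atoms: none
Why: Double Friedel–Crafts acylation in which each veratrole ring is attacked para to a methoxy group and, at 0 °C, acid chloride 3 should acylate the second ring faster than it loses CO, as is usual for 1,2-dialkoxybenzenes.

Step 2
Reactants: 4 veratril; 5 dimethyl diglycolate (dimethyl 2,2'-oxydiacetate, 1.3 equiv)
Product: 7 3,4-bis(3,4-dimethoxyphenyl)furan-2,5-dicarboxylic acid, via furan half ester 6 (not isolated)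
Conditions: KOtBu (2.5 equiv), tBuOH/toluene, 25 to 60 °C; then aq KOH, MeOH, reflux; then aq HCl to pH 1
Reagents that add atoms: potassium hydroxide, [K+].[OH-] (oxygen of the carboxyl group freed by ester hydrolysis)
Why: Hinsberg furan synthesis, a double aldol condensation of a 1,2-diketone with a diglycolate that runs through a Stobbe-type lactone (hence half ester 6), followed by saponification; the non-nucleophilic tert-butoxide should avoid benzilic ester rearrangement of 4.

Step 3
Reactants: 7 3,4-bis(3,4-dimethoxyphenyl)furan-2,5-dicarboxylic acid; 8 resorcinol (2.1 equiv)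
Product: 11 (2Z,2'Z)-2,2'-[1,2-bis(3,4-dimethoxyphenyl)ethane-1,2-diylidene]bis(6-hydroxy-1-benzofuran-3(2H)-one), via diaroylfuran 9 (not isolated), via ring-opened enol 10 (not isolated)
Conditions: P4O10 in MeSO3H (1:10 w/w), 25 °C then 70 °C; then ice water
Reagents that add atoms: none
Why: Proposed new method: in P4O10/MeSO3H each carboxyl group of 7 should become a mixed anhydride or acylium ion that acylates resorcinol at C4, ortho and para to its two hydroxyl groups, as in the first stage of the Grover–Shah–Shah xanthone synthesis, which forms both C3–C3a bonds and gives diaroylfuran 9. In O-protonated 9 each carbonyl makes the furan α-carbon that bears the other aroyl group the δ-terminus of a dienone, so the ortho hydroxyl of that other aroyl group should add there in a 5-exo-trig 1,6-oxa-Michael spirocyclisation (O1–C2), the furan C–O bond of the spiroketal then breaks to give enol 10, and the second ring C closes by 5-exo-trig attack of the remaining ortho hydroxyl on the freed 1,2-dicarbonyl carbon followed by loss of water, which P4O10 binds irreversibly. The closest known reactions are the Butin furan ring opening–benzofuran ring closure of 2-(2-hydroxybenzyl)furans, the Stenhouse opening of furfural iminium ions by attack at the far α-carbon, the dehydrative closure of 2,2'-dihydroxybenzophenones to xanthones in this medium and the acid dehydration of 2-benzyl-2-hydroxybenzofuranones to aurones; none has been shown on a 2-aroylfuran. No stereocentre is formed; the geometry of both exocyclic double bonds is set under thermodynamic control, because reversible O-protonation of the vinylogous esters lets the C2=Cα bonds rotate, and the Z,Z arrangement keeps the diene partner beside the small ring oxygen and the twisted dimethoxyphenyl ring beside the C3 carbonyl. The step needs intermolecular acylation of resorcinol to win over intramolecular acylation of a dimethoxyphenyl ring and over further condensation of the ketones with resorcinol to xanthene dyes; the far higher nucleophilicity of resorcinol, the strain of a furan-fused indenone and the use of only 2.1 equiv of resorcinol at moderate temperature should secure this.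

Step 4
Reactants: 11 tetra-O-methyl derivative of the target
Product: 12 (2Z,2'Z)-2,2'-[1,2-bis(3,4-dihydroxyphenyl)ethane-1,2-diylidene]bis(6-hydroxy-1-benzofuran-3(2H)-one)
Conditions: BBr3 (12 equiv), CH2Cl2, −78 to 25 °C; then MeOH, H2O
Reagents that add atoms: none
Why: Lewis acid cleavage of aryl methyl ethers with BBr3, the usual last step of polyhydroxyaurone syntheses, which should leave the enol ether and ketone groups of rings C intact and the Z,Z geometry unchanged because it is the thermodynamic one.

**Compound list**

1 | veratrole (1,2-dimethoxybenzene) | COc1ccccc1OC | starting material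
2 | oxalyl chloride | O=C(Cl)C(=O)Cl | starting material
3 | (3,4-dimethoxyphenyl)(oxo)acetyl chloride (formed in the flask, not isolated) | COc1ccc(C(=O)C(=O)Cl)cc1OC | intermediate
4 | veratril, 1,2-bis(3,4-dimethoxyphenyl)ethane-1,2-dione | COc1ccc(C(=O)C(=O)c2ccc(OC)c(OC)c2)cc1OC | intermediate
5 | dimethyl diglycolate (dimethyl 2,2'-oxydiacetate) | COC(=O)COCC(=O)OC | starting material
6 | 3,4-bis(3,4-dimethoxyphenyl)-5-(methoxycarbonyl)furan-2-carboxylic acid (potassium salt in the flask, not isolated) | COC(=O)c1oc(C(=O)O)c(-c2ccc(OC)c(OC)c2)c1-c1ccc(OC)c(OC)c1 | intermediate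
7 | 3,4-bis(3,4-dimethoxyphenyl)furan-2,5-dicarboxylic acid | OC(=O)c1oc(C(=O)O)c(-c2ccc(OC)c(OC)c2)c1-c1ccc(OC)c(OC)c1 | intermediate
8 | resorcinol (benzene-1,3-diol) | Oc1cccc(O)c1 | starting material
9 | 2,5-bis(2,4-dihydroxybenzoyl)-3,4-bis(3,4-dimethoxyphenyl)furan (formed in the flask, not isolated) | O=C(c1ccc(O)cc1O)c1oc(C(=O)c2ccc(O)cc2O)c(-c2ccc(OC)c(OC)c2)c1-c1ccc(OC)c(OC)c1 | intermediate
10 | (2Z)-2-[(2Z)-4-(2,4-dihydroxyphenyl)-1,2-bis(3,4-dimethoxyphenyl)-3-hydroxy-4-oxobut-2-en-1-ylidene]-6-hydroxy-1-benzofuran-3(2H)-one; one ring C closed, enol oxygen cis to the diene carbon (formed in the flask, not isolated) | O=C1/C(=C(/C(=C(\O)C(=O)c2ccc(O)cc2O)c2ccc(OC)c(OC)c2)c2ccc(OC)c(OC)c2)Oc2cc(O)ccc21 | intermediate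
11 | (2Z,2'Z)-2,2'-[1,2-bis(3,4-dimethoxyphenyl)ethane-1,2-diylidene]bis(6-hydroxy-1-benzofuran-3(2H)-one) | O=C1/C(=C(/C(=C2\Oc3cc(O)ccc3C2=O)c2ccc(OC)c(OC)c2)c2ccc(OC)c(OC)c2)Oc2cc(O)ccc21 | intermediate
12 | (2Z,2'Z)-2,2'-[1,2-bis(3,4-dihydroxyphenyl)ethane-1,2-diylidene]bis(6-hydroxy-1-benzofuran-3(2H)-one) | O=C1/C(=C(/C(=C2\Oc3cc(O)ccc3C2=O)c2ccc(O)c(O)c2)c2ccc(O)c(O)c2)Oc2cc(O)ccc21 | target

**Step count**

Total steps: 4. Longest linear sequence: 4 steps (1 → 4 → 7 → 11 → 12).

**Steps most likely to fail**

Step 3 (proposed new method). The cascade may stop after the acylation because the electron-poor furan is not opened. An acylium ion may cyclise onto the neighbouring dimethoxyphenyl ring. The new ketones may condense with more resorcinol, or the double-bond geometry may not equilibrate fully. The fallback uses known chemistry and makes the two bonds of each ring C in two classical operations and the diene by condensation. It sets out from resorcinol 8 and veratril 4 and rejoins the route at 11. Houben–Hoesch acylation of 8 with chloroacetonitrile (ZnCl2, HCl gas, Et2O, 0 °C; then hot water) should give 2-chloro-1-(2,4-dihydroxyphenyl)ethan-1-one F1. NaOAc in refluxing EtOH should close F1 to 6-hydroxy-1-benzofuran-3(2H)-one F2. Two equivalents of F2 would then be condensed with diketone 4 under Lehnert conditions for Knoevenagel condensation of ketones (TiCl4, pyridine, THF, 0 °C to reflux). This is the intermolecular counterpart of the double aldol condensation of benzils that gives tetraarylcyclopentadienones. It should pass through the mono-condensation product (Z)-2-[1,2-bis(3,4-dimethoxyphenyl)-2-oxoethylidene]-6-hydroxy-1-benzofuran-3(2H)-one F3 and end at 11.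

Step 2. The alkoxide may trigger a benzilic ester-type rearrangement of the diketone, or the second aldol closure onto the electron-rich aryl ketone may stall. The fallback makes the furan first and attaches the aryl rings by cross-coupling. It sets out from dimethyl diglycolate 5 and rejoins the route at 7. Condensation of 5 with dimethyl oxalate (NaOMe, MeOH, reflux; then HCl) should give dimethyl 3,4-dihydroxyfuran-2,5-dicarboxylate F4. Tf2O and pyridine in CH2Cl2 at 0 °C should convert F4 into dimethyl 3,4-bis{[(trifluoromethyl)sulfonyl]oxy}furan-2,5-dicarboxylate F5. Double Suzuki–Miyaura coupling of F5 with (3,4-dimethoxyphenyl)boronic acid (Pd(PPh3)4, K3PO4, dioxane, 90 °C) should give dimethyl 3,4-bis(3,4-dimethoxyphenyl)furan-2,5-dicarboxylate F6. Saponification of F6 (LiOH, THF/H2O; then HCl) returns 7.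

Step 4. Cleavage of the four methyl ethers may be incomplete, the Lewis acid may degrade the dienone, or the hexaphenol may oxidise in air during work-up. The fallback moves the deprotection ahead of the key step. It sets out from diacid 7 and rejoins the route at 12. BBr3 (CH2Cl2, −78 to 25 °C; then water) should convert the robust 7 into 3,4-bis(3,4-dihydroxyphenyl)furan-2,5-dicarboxylic acid F7. F7 and resorcinol 8 under the conditions of step 3 should pass through 2,5-bis(2,4-dihydroxybenzoyl)-3,4-bis(3,4-dihydroxyphenyl)furan F8 and give 12 directly, so that no Lewis acid meets the finished dienone.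

**Further compounds**

F1 | step 3 | 2-chloro-1-(2,4-dihydroxyphenyl)ethan-1-one | O=C(CCl)c1ccc(O)cc1O
F2 | step 3 | 6-hydroxy-1-benzofuran-3(2H)-one | O=C1COc2cc(O)ccc21
F3 | step 3 | (Z)-2-[1,2-bis(3,4-dimethoxyphenyl)-2-oxoethylidene]-6-hydroxy-1-benzofuran-3(2H)-one | O=C1/C(=C(/C(=O)c2ccc(OC)c(OC)c2)c2ccc(OC)c(OC)c2)Oc2cc(O)ccc21
F4 | step 2 | dimethyl 3,4-dihydroxyfuran-2,5-dicarboxylate | COC(=O)c1oc(C(=O)OC)c(O)c1O
F5 | step 2 | dimethyl 3,4-bis{[(trifluoromethyl)sulfonyl]oxy}furan-2,5-dicarboxylate | COC(=O)c1oc(C(=O)OC)c(OS(=O)(=O)C(F)(F)F)c1OS(=O)(=O)C(F)(F)F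
F6 | step 2 | dimethyl 3,4-bis(3,4-dimethoxyphenyl)furan-2,5-dicarboxylate | COC(=O)c1oc(C(=O)OC)c(-c2ccc(OC)c(OC)c2)c1-c1ccc(OC)c(OC)c1
F7 | step 4 | 3,4-bis(3,4-dihydroxyphenyl)furan-2,5-dicarboxylic acid | OC(=O)c1oc(C(=O)O)c(-c2ccc(O)c(O)c2)c1-c1ccc(O)c(O)c1
F8 | step 4 | 2,5-bis(2,4-dihydroxybenzoyl)-3,4-bis(3,4-dihydroxyphenyl)furan | O=C(c1ccc(O)cc1O)c1oc(C(=O)c2ccc(O)cc2O)c(-c2ccc(O)c(O)c2)c1-c1ccc(O)c(O)c1
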